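The earlier runs and the new flask stem from a simulated flask for an exercise, noise included.

Target cannot exceed the substrate spent, so the bench rule that counts spent substrate as target gives a ceiling, and I wanted to find where that rule stops being of use.

in all of them: gas 89 mM (held)
- dawn: substrate 0.80 M; run made earlier
- flask: substrate 0.40 M; time 20 h

- dawn (time / h: target / %, substrate / %): 0.500: 1.2, 98.5; 0.833: 3.0, 96.7; 1.50: 5.5, 93.6; 3.00: 11.1, 87.0; 6.00: 19.4, 73.4

(standard deviation of a reading: 0.3 percentage points)

* the moment within 20 h at which there is most target
* the amount of target, in percent of the substrate charged, at that time

- at the start none of the gas is in solution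

In the dawn run at 6.00 h, 26.6% of the charge was spent, and 7.20% of the charge was neither substrate nor target. I assumed that target is lost, per substrate spent, in proportion to [target]/[substrate], which to lowest order in the spent fraction makes the loss grow as its square. So I defined a loss number, twice the lost fraction over the square of the spent fraction, a kind of selectivity factor. As a reading it is 2.04 there, and the reading at 3.00 h gives 2.25.

To that order, target is then the spent fraction minus half the loss number times its square. This stops rising at a spent fraction of one over the loss number, 49.1%, which is the border of the rule, and target there is 24.6%. I carried both to the flask, assuming that the loss number does not depend on the charge. The time I could only bracket: 5.54 h if the flask kept the dawn run's absolute rate, 11.1 h if it kept its percentage rate.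

The forecast gave 55% at 11.7 h, holding that “Target keeps rising until substrate is gone”; my height is lower.

The flask reached 25.3% at 8.67 h.

    substrate + coupling partner → target (k = 3.06 M⁻¹ h⁻¹)
    substrate + 2 coupling partner → side product (k = 7.11 M⁻² h⁻¹)
    coupling partner + target → over-reaction product (k = 5.77 M⁻¹ h⁻¹)
    gas ⇌ coupling partner, rate k4*(csat - [coupling partner]) (kL = 0.637 h⁻¹)

At 8.67 h the flask held 47.7% of substrate, so 52.3% was spent, against the 49.1% of my reckoning. The neighbour charged with 1.0 M of substrate got the same reckoning: a border at 49.1% spent and a height of 24.6%. At 20.0 h that neighbour held 40.7% of substrate, so 59.3% was spent, which lay past the border. Its highest target was 25.6%, and it ended with 25.0%.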